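**Remarks on the chemistry**
- The six phenols are carried as benzyl ethers. These withstand BF3·OEt2/Et3SiH and DDQ and leave under neutral hydrogenolysis. Acetal ethers would be at risk under BF3·OEt2 and would need acid at the end, which the three oxygen-activated benzylic C–O bonds of the target would not survive. The bonds, rings and skeletons of the key step are unchanged by this choice.
- The γ-hydroxy ketones 18 and 19 can close to a cyclic hemiketal (17 for 18); the open hydroxy ketone is taken as the isolated form.

## Structural features

The target is a 2,3,4,5-tetrasubstituted oxolane (ring A: O1, C2–C5). It carries a 4-hydroxyphenyl group at C2, a 2,4-dihydroxybenzoyl group at C3, an (R)-hydroxy(4-hydroxyphenyl)methyl group at C4 and a 2,4-dihydroxyphenyl group at C5. Five stereocentres stand in an unbroken row (C2, C3, C4, C5 and the carbinol carbon on C4), all R. C2/C3 are trans, C3/C4 and C4/C5 are cis, so the C5 aryl group sits on the crowded face next to the C4 side chain. Three benzylic C–O bonds (C2–O1, C5–O1 and the carbinol C–OH) are each activated by an ortho or para phenol and ionise easily in acid; C3–H is α to the ketone with O1 as a β-leaving group, and the ketone can close on the carbinol oxygen to a hemiketal. The real difficulty is twofold: the all-cis C3–C4–C5 array, and the fact that the two halves of an otherwise dimeric skeleton differ in oxidation level (aryl ketone on one side, benzylic ether on the other). The key step exploits the latent ring B (C3, ketone carbon, O, carbinol carbon, C4). With ring B closed the molecule is a cis-fused, C2-symmetric 3,7-dioxabicyclo[3.3.0]octane in which C5 and the ketone carbon are equivalent benzylic ether carbons with their aryl groups on the concave face, so both can come from one twofold aryl addition and hydride delivery to a symmetric dilactone.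

## Logic of the disconnections

**19 ⇒ 18.** The six phenolic O–H bonds of 19 are replaced by O–CH2Ph bonds. Free phenols would quench the aryllithium, react with DDQ and make every benzylic C–O bond acid-labile in the Lewis-acid step. Nothing is gained in skeleton, but all earlier steps become possible. The forward step must cleave six aryl benzyl ethers under neutral conditions and leave three benzylic C–O bonds and the aryl ketone intact.

**18 ⇒ 16 (through 17).** The ketone C=O and the carbinol O–H of 18 are rejoined as one C–O–C bridge, and the carbonyl carbon regains a hydrogen. This is the simplifying cut: 16 is C2-symmetric, its six stereocentres are three equivalent pairs, and the ketone carbon and C5 of 19 become one kind of carbon. The forward oxidation must strike only one of two equivalent benzylic ether C–H bonds and must prefer them to the two C–H bonds next to the less electron-rich rings.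

**16 ⇒ 11 + 13 (through 14 and 15).** At each of the two equivalent carbons of 16 the C–aryl bond and the C–H bond are cut; the carbon returns to a lactone carbonyl of 11 and each aryl group to one molecule of 13, so two molecules of 13 are needed for one of 11. Four aryl groups become two, two stereocentres disappear, and the nucleophile is one simple aryl metal. Each carbonyl must take exactly one aryl group, and hydride must then arrive on the convex face of both rings.

**13 ⇒ 12.** The two O–benzyl bonds are cut. The bromine is kept as the marker for metalation, because direct lithiation of the unbrominated diether would occur between the two oxygens. The forward step is a plain twofold O-alkylation.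

**11 ⇒ 10 ⇒ 9.** The ring-fusion C–H of 11 is traced to a C–Br bond in 10; that C–Br bond and the neighbouring benzylic C–O bond of 10 are then cut together to the alkene and carboxylic acid of 9. The carboxyl group can reach the alkene only from its own face, the ring fusion can only be cis, and anti addition to an alkene of fixed geometry defines the aryl-bearing carbon. One ring and two stereocentres are removed. The electrophile must attack the alkene and not the arenes, and the halogen must later be removed without base.

**9 ⇒ 8 ⇒ 6 + 2 (through 7).** The acyl–N bond of 8 is restored, then the lactone acyl–O bond and the C–C bond between the imide α-carbon and the aryl carbinol carbon are cut. This is the only step that needs external chirality; both stereocentres of 9 come from one auxiliary-controlled syn-aldol. The forward step must enolise the CH2 between imide and alkene, react at the α-carbon, and keep the alkene geometry.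

**6 ⇒ 3 + 4 (through 5); 3 ⇒ 1 + 2.** The N–acyl bond and then the C=C bond are cut. The condensation that forms 3 differentiates the two carboxyl groups without extra steps: the free acid is on the CH2 arm (for 4), the ester on the alkene carbon (the future lactone carbonyl). The forward step must give the E alkene.

## Other disconnections considered

**Alternative 1:** The cut is at the two bonds between the lactone ring oxygens and the benzylic carbons of the dilactone (O3–C2 and O7–C6; in 19 these are O1–C2 and the carbinol C–O bond). The bicycle unfolds to the C2-symmetric diacid A2, (2S,3S)-2,3-bis(4-hydroxybenzyl)succinic acid. In the forward step DDQ would dehydrogenate each 4-hydroxybenzyl group to a para-quinone methide, and the carboxyl group on the farther α-carbon would add to the methide carbon in a 5-exo closure; done twice, this gives the free-phenol dilactone A1.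
- In its favour: both ring-fusion centres are already in A2, only a cis fusion can form, and two rings and two stereocentres arise in one operation without halogen or tin.
- Where it is equal or better: in ring construction per step it is the better plan (one step against steps 5 and 6 here). In mechanism the two are equals, since in both a carboxyl group captures a 4-oxygenated benzylic electrophile. In step count to 11 the two are about equal (about six steps each), because A2 needs its own asymmetric synthesis of about four steps and A1 must then be benzylated.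
- Against it here: the exo placement of the aryl groups would rest on conformational preference of the quinone methides, not on a stereospecific event. A1 has free phenols and can re-open through the quinone methide under the basic conditions of its benzylation.
- Comparison: structurally the chosen plan fixes one aryl carbon by the aldol and the other by anti addition to a defined alkene; the alternative is judged less secure in stereocontrol and handling.

**Alternative 2:** The cut is at the two C–C bonds between the ring-fusion carbons and the aryl-bearing carbons of the dilactone (C1–C2 and C5–C6; in 19 the C2–C3 bond and the bond from C4 to the carbinol carbon). In the forward step the bis-imide A3, a succinyl unit bound to two molecules of 4, would be enolised on both sides with Bu2BOTf and an amine. The bis(boron enolate) would add to two molecules of the aldehyde A4 to give the C2-symmetric bis-syn-aldol A5; no ring closes in this step. Lactonisation of each hydroxyl on the farther imide carbonyl, with loss of both molecules of 4, would then give the dilactone A6.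
- In its favour: all four stereocentres of the dilactone come from one reagent-controlled reaction run twice, the symmetry is used from the first step, and a twofold auxiliary-controlled event raises the enantiomeric purity of the symmetric product.
- Where it is equal or better: in step economy it is clearly better (about three steps to the dilactone against six). In control of the aryl carbinol centres it is the equal of the chosen plan, since the same closed transition state is used.
- Against it here: two boron enolates must form on neighbouring carbons of one four-carbon chain, and the second aldol must take place next to a boron aldolate. If the first aldolate lactonises early, the remaining methylene is no longer next to an auxiliary-bearing carbonyl; a lactone enolate would be expected to take the second aldehyde trans to the ring substituent, the ring-fusion configuration that cannot close the second lactone.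
- Comparison: the chosen plan avoids this by making the second aryl-bearing carbon on an sp2 carbon and closing the ring by anti addition, at the cost of three more steps. The alternative is shorter and structurally more elegant but hangs on one untested twofold enolisation.

**Alternative 3:** The cut is at the two lactone acyl–oxygen bonds and the two carbinol C–H bonds. This leads to the bis(β-keto ester) A7, dimethyl 2,3-bis[4-(methoxymethoxy)benzoyl]succinate, whose two α-carbons epimerise freely. In the forward step an (R)-selective ketoreductase with NADPH recycling would reduce both aryl ketones, and each new hydroxyl would lactonise on the farther ester, closing both γ-lactone rings of A6.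
- In its favour: no stoichiometric chiral reagent, neutral aqueous conditions under which any phenol ether is safe, and catalyst control of the carbinol configuration.
- Where it is equal or better: in step economy it is the best of all (about three steps to the dilactone). In control of the carbinol carbons it is at least the equal of the aldol used here.
- Against it here: the enzyme sets only the two carbinol carbons. The ring-fusion carbons are set by which epimer is reduced and lactonised; once the first lactone has closed, one of them is locked, and reduction of the wrong epimer at the second ketone would give a hydroxy lactone that can neither close nor return. A7 is also a 1,4-diketone that can cyclodehydrate to a furan, is largely enolised, and is a crowded substrate whose acceptance would have to be found by screening.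
- Comparison: the chosen plan derives each centre from an enforced geometry, the alternative from dynamic selection. The alternative is shorter but less predictable.

Key step: step 8

## Route

**Step 1**
Reactants: 1 dimethyl succinate; 2 4-(benzyloxy)benzaldehyde
Product: 3 (3E)-4-[4-(benzyloxy)phenyl]-3-(methoxycarbonyl)but-3-enoic acid
Conditions: NaOMe, MeOH, reflux; then aq. HCl
Reagents that add atoms: none
Why: Stobbe condensation: the succinate enolate adds to the aldehyde, the aldolate lactonises on the far ester and the lactone opens by elimination, which leaves the acid on the CH2 arm, the ester on the alkene carbon and the aryl group trans to that ester (E); no stereocentre is formed.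

**Step 2**
Reactants: 3 (3E)-4-[4-(benzyloxy)phenyl]-3-(methoxycarbonyl)but-3-enoic acid; 4 (4R)-4-benzyl-1,3-oxazolidin-2-one
Product: 6 methyl (2E)-2-{2-[(4R)-4-benzyl-2-oxo-1,3-oxazolidin-3-yl]-2-oxoethyl}-3-[4-(benzyloxy)phenyl]prop-2-enoate, via mixed pivalic anhydride 5 (not isolated)
Conditions: PivCl, Et3N, THF, −20 °C; then 4, LiCl, −20 °C → rt
Reagents that add atoms: none
Why: N-acylation of an oxazolidinone through a mixed anhydride: the hindered pivaloyl carbonyl of 5 is not attacked, so the LiCl-activated oxazolidinone takes the substrate acyl group; the conjugated methyl ester and the E alkene are not touched.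

**Step 3**
Reactants: 6 methyl (2E)-2-{2-[(4R)-4-benzyl-2-oxo-1,3-oxazolidin-3-yl]-2-oxoethyl}-3-[4-(benzyloxy)phenyl]prop-2-enoate; 2 4-(benzyloxy)benzaldehyde
Product: 8 (4R)-4-benzyl-3-{[(2R,3R,4E)-2-[4-(benzyloxy)phenyl]-4-{[4-(benzyloxy)phenyl]methylidene}-5-oxooxolan-3-yl]carbonyl}-1,3-oxazolidin-2-one, via open syn-aldol adduct 7 (not isolated)
Conditions: Bu2BOTf, iPr2NEt, CH2Cl2, −78 → 0 °C; 2, −78 → 0 °C; pH 7 buffer, MeOH, H2O2, 0 °C; then PPTS (cat.), PhMe, 50 °C
Reagents that add atoms: none
Why: Evans syn-aldol: soft enolisation of the CH2 between imide and alkene gives the Z(O) boron enolate, which adds to the aldehyde at its α-carbon through a closed chair transition state on the face away from the benzyl group of the (R)-auxiliary, setting both new centres (R at the α-carbon, R at the carbinol, syn); the γ-hydroxy α-alkylidene ester 7 then lactonises (5-exo-trig) with loss of methanol, and the alkene geometry is kept.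

**Step 4**
Reactants: 8 (4R)-4-benzyl-3-{[(2R,3R,4E)-2-[4-(benzyloxy)phenyl]-4-{[4-(benzyloxy)phenyl]methylidene}-5-oxooxolan-3-yl]carbonyl}-1,3-oxazolidin-2-one
Product: 9 (2R,3R,4E)-2-[4-(benzyloxy)phenyl]-4-{[4-(benzyloxy)phenyl]methylidene}-5-oxooxolane-3-carboxylic acid
Conditions: LiOH, H2O2, THF–H2O, 0 °C; Na2SO3; aq. HCl to pH 2
Reagents that add atoms: hydrogen peroxide, OO (as LiOOH; supplies the hydroxyl oxygen of the acid)
Why: Hydroperoxide cleavage of an N-acyl oxazolidinone: LiOOH attacks the exocyclic imide carbonyl, the peracid is reduced by sulfite and 4 is recovered; the α-centre should not be enolised at 0 °C (allylic strain in the imide, then a carboxylate), and a lactone that opens re-closes on acidification.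

**Step 5**
Reactants: 9 (2R,3R,4E)-2-[4-(benzyloxy)phenyl]-4-{[4-(benzyloxy)phenyl]methylidene}-5-oxooxolane-3-carboxylic acid
Product: 10 (1S,2S,5R,6R)-2,6-bis[4-(benzyloxy)phenyl]-1-bromo-3,7-dioxabicyclo[3.3.0]octane-4,8-dione (both aryl groups exo; bromine on the convex face at the ring fusion)
Conditions: NBS (1.05 equiv), 2,6-lutidine (cat.), CH2Cl2, −20 → 0 °C, dark
Reagents that add atoms: N-bromosuccinimide, BrN1C(=O)CCC1=O
Why: Bromolactonisation of a γ-aryl β,γ-unsaturated acid in the 5-endo mode: bromine adds to the ring carbon of the alkene and the carboxyl group captures the 4-alkoxybenzylic carbon; the tether lets the acid reach the alkene only from its own face, so the ring fusion is cis with bromine on the convex face, and anti addition to the E alkene places the new aryl group exo.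

**Step 6**
Reactants: 10 (1S,2S,5R,6R)-2,6-bis[4-(benzyloxy)phenyl]-1-bromo-3,7-dioxabicyclo[3.3.0]octane-4,8-dione
Product: 11 (1R,2R,5R,6R)-2,6-bis[4-(benzyloxy)phenyl]-3,7-dioxabicyclo[3.3.0]octane-4,8-dione (exo,exo)
Conditions: Bu3SnH, AIBN (cat.), PhMe, 80 °C
Reagents that add atoms: none
Why: Radical chain dehalogenation of an α-bromo lactone: the tertiary α-acyl radical at the ring fusion can take hydrogen only on the convex face, because the trans-fused bicycle is too strained, so the cis-fused dilactone results; no base or metal enolate is involved, so the β-acyloxy group is not eliminated.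

**Step 7**
Reactants: 12 4-bromobenzene-1,3-diol
Product: 13 2,4-bis(benzyloxy)-1-bromobenzene
Conditions: BnBr (2.2 equiv), K2CO3, DMF, rt
Reagents that add atoms: benzyl bromide, BrCc1ccccc1 (two equivalents, one for each phenol)
Why: Williamson ether synthesis on both phenols; the bromine is kept as the site of the later halogen–lithium exchange.

**Step 8**
Reactants: 11 (1R,2R,5R,6R)-2,6-bis[4-(benzyloxy)phenyl]-3,7-dioxabicyclo[3.3.0]octane-4,8-dione; 13 2,4-bis(benzyloxy)-1-bromobenzene (two molar equivalents, one for each lactone carbonyl)
Product: 16 (1R,2R,4R,5R,6R,8R)-4,8-bis[2,4-bis(benzyloxy)phenyl]-2,6-bis[4-(benzyloxy)phenyl]-3,7-dioxabicyclo[3.3.0]octane (2,6-exo-4,8-endo), via [2,4-bis(benzyloxy)phenyl]lithium 14 (not isolated), via bis-lactol 15 (not isolated)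
Conditions: 13 (2.3 equiv), n-BuLi (2.2 equiv), THF, −78 °C; 11 (1.0 equiv), THF, −78 °C; AcOH, −78 °C; solvent exchange to CH2Cl2; Et3SiH, BF3·OEt2 (promoter), −78 → −40 °C
Reagents that add atoms: a second equivalent of 2,4-bis(benzyloxy)-1-bromobenzene, Brc1ccc(OCc2ccccc2)cc1OCc1ccccc1 (compound 13; it delivers the second 2,4-bis(benzyloxy)phenyl group through 14)
Why: Bromine–lithium exchange on two equivalents of 13 gives aryllithium 14, which adds once to each lactone carbonyl of 11 on the open convex face; the lithium hemiketalates do not collapse at −78 °C, so no ketone is exposed while nucleophile is present, and protonation gives bis-lactol 15 (in ring–chain equilibrium with its hydroxy ketone forms). BF3·OEt2 then ionises each hemiketal to a cyclic oxocarbenium ion stabilised by the 2,4-dialkoxyphenyl group, and Et3SiH transfers hydride to it. The closest known reaction type is the addition of aryllithium reagents to five-membered aldonolactones followed by silane reduction of the aryl lactols, as used for C-aryl glycosides. No ring is closed: both five-membered rings of 11 are kept, and a lactol that has opened re-closes by 5-exo addition of its hydroxyl to the activated ketone before reduction. The two new stereocentres (C4 and C8) are controlled by the cis-fused bicycle: the concave face of each oxocarbenium carbon is covered by the other ring, so hydride enters on the convex face, syn to the ring-fusion hydrogen, and the new aryl group ends on the concave face, cis to the neighbouring ring-fusion substituent as C5 of 19 requires. The step needs one addition per carbonyl, addition faster than deprotonation of the acidic ring-fusion C–H, and ionisation of the hemiketals in preference to the benzylic ethers; low temperature, the stable hemiketalates and the inert benzyl ethers should secure these, and because 11 is C2-symmetric no selection between the two carbonyls is needed. Material lost by deprotonation would undergo β-elimination to an arylidene lactone carboxylate of the type of 9 and could be returned to step 5.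

**Step 9**
Reactants: 16 (1R,2R,4R,5R,6R,8R)-4,8-bis[2,4-bis(benzyloxy)phenyl]-2,6-bis[4-(benzyloxy)phenyl]-3,7-dioxabicyclo[3.3.0]octane
Product: 18 [2,4-bis(benzyloxy)phenyl][(2R,3R,4R,5R)-5-[2,4-bis(benzyloxy)phenyl]-2-[4-(benzyloxy)phenyl]-4-{(R)-[4-(benzyloxy)phenyl](hydroxy)methyl}oxolan-3-yl]methanone, via cyclic hemiketal 17 (not isolated)
Conditions: DDQ (1.0 equiv), CH2Cl2–pH 7 buffer (10:1), 0 °C, stopped at partial conversion
Reagents that add atoms: water, O
Why: DDQ oxidation of an electron-rich benzylic ether: hydride is abstracted from the C–H next to a 2,4-dialkoxyphenyl ring (exo, on the open convex face), the C–H bonds next to the 4-alkoxyphenyl rings are endo and less activated, water traps the oxocarbenium ion and hemiketal 17 opens to ketone and carbinol without touching a stereocentre; the two reactive sites are equivalent, so the step is run to partial conversion, and recovered 16 as well as doubly oxidised material (the open form of 15) can be returned to the reduction of step 8.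

**Step 10**
Reactants: 18 [2,4-bis(benzyloxy)phenyl][(2R,3R,4R,5R)-5-[2,4-bis(benzyloxy)phenyl]-2-[4-(benzyloxy)phenyl]-4-{(R)-[4-(benzyloxy)phenyl](hydroxy)methyl}oxolan-3-yl]methanone
Product: 19 (2,4-dihydroxyphenyl)[(2R,3R,4R,5R)-5-(2,4-dihydroxyphenyl)-4-[(R)-hydroxy(4-hydroxyphenyl)methyl]-2-(4-hydroxyphenyl)oxolan-3-yl]methanone
Conditions: H2 (1 atm), 10% Pd/C, EtOAc–THF, rt, stopped when the last benzyl ether is gone
Reagents that add atoms: none
Why: Catalytic hydrogenolysis of aryl benzyl ethers under neutral conditions; without acid the benzylic C–O bonds of 2-aryl oxolanes, benzylic alcohols and hydrogen-bonded aryl ketones are cleaved or reduced much more slowly than O-benzyl groups, and neither acid nor base is present to ionise a benzylic ether or to enolise C3.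

## Compound list

1 | dimethyl succinate | COC(=O)CCC(=O)OC | starting material
2 | 4-(benzyloxy)benzaldehyde | O=Cc1ccc(OCc2ccccc2)cc1 | starting material
3 | (3E)-4-[4-(benzyloxy)phenyl]-3-(methoxycarbonyl)but-3-enoic acid | COC(=O)/C(=C/c1ccc(OCc2ccccc2)cc1)CC(O)=O | intermediate
4 | (4R)-4-benzyl-1,3-oxazolidin-2-one | O=C1N[C@H](Cc2ccccc2)CO1 | starting material
5 | mixed anhydride of 3 with pivalic acid | COC(=O)/C(=C/c1ccc(OCc2ccccc2)cc1)CC(=O)OC(=O)C(C)(C)C | intermediate
6 | methyl (2E)-2-{2-[(4R)-4-benzyl-2-oxo-1,3-oxazolidin-3-yl]-2-oxoethyl}-3-[4-(benzyloxy)phenyl]prop-2-enoate | COC(=O)/C(=C/c1ccc(OCc2ccccc2)cc1)CC(=O)N1C(=O)OC[C@H]1Cc1ccccc1 | intermediate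
7 | methyl (2E,3R,4R)-3-{[(4R)-4-benzyl-2-oxo-1,3-oxazolidin-3-yl]carbonyl}-4-[4-(benzyloxy)phenyl]-2-{[4-(benzyloxy)phenyl]methylidene}-4-hydroxybutanoate | COC(=O)/C(=C/c1ccc(OCc2ccccc2)cc1)[C@H]([C@@H](O)c1ccc(OCc2ccccc2)cc1)C(=O)N1C(=O)OC[C@H]1Cc1ccccc1 | intermediate
8 | (4R)-4-benzyl-3-{[(2R,3R,4E)-2-[4-(benzyloxy)phenyl]-4-{[4-(benzyloxy)phenyl]methylidene}-5-oxooxolan-3-yl]carbonyl}-1,3-oxazolidin-2-one | O=C1O[C@@H](c2ccc(OCc3ccccc3)cc2)[C@H](C(=O)N2C(=O)OC[C@H]2Cc2ccccc2)/C1=C\c1ccc(OCc2ccccc2)cc1 | intermediate
9 | (2R,3R,4E)-2-[4-(benzyloxy)phenyl]-4-{[4-(benzyloxy)phenyl]methylidene}-5-oxooxolane-3-carboxylic acid | O=C1O[C@@H](c2ccc(OCc3ccccc3)cc2)[C@H](C(O)=O)/C1=C\c1ccc(OCc2ccccc2)cc1 | intermediate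
10 | (1S,2S,5R,6R)-2,6-bis[4-(benzyloxy)phenyl]-1-bromo-3,7-dioxabicyclo[3.3.0]octane-4,8-dione | O=C2[C@]1(Br)[C@H]([C@@H](O2)c3ccc(OCc4ccccc4)cc3)C(=O)O[C@H]1c1ccc(OCc2ccccc2)cc1 | intermediate
11 | (1R,2R,5R,6R)-2,6-bis[4-(benzyloxy)phenyl]-3,7-dioxabicyclo[3.3.0]octane-4,8-dione (exo,exo) | O=C2[C@@H]1[C@H]([C@@H](O2)c3ccc(OCc4ccccc4)cc3)C(=O)O[C@H]1c1ccc(OCc2ccccc2)cc1 | intermediate
12 | 4-bromobenzene-1,3-diol (4-bromoresorcinol) | Oc1ccc(Br)c(O)c1 | starting material
13 | 2,4-bis(benzyloxy)-1-bromobenzene | Brc1ccc(OCc2ccccc2)cc1OCc1ccccc1 | intermediate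
14 | [2,4-bis(benzyloxy)phenyl]lithium | [Li]c1ccc(OCc2ccccc2)cc1OCc1ccccc1 | intermediate
15 | (1R,2R,5R,6R)-4,8-bis[2,4-bis(benzyloxy)phenyl]-2,6-bis[4-(benzyloxy)phenyl]-3,7-dioxabicyclo[3.3.0]octane-4,8-diol (bis-lactol, C4 and C8 not assigned) | OC2(c3ccc(OCc4ccccc4)cc3OCc3ccccc3)[C@@H]1[C@H]([C@@H](O2)c3ccc(OCc4ccccc4)cc3)C(O)(c3ccc(OCc4ccccc4)cc3OCc3ccccc3)O[C@H]1c1ccc(OCc2ccccc2)cc1 | intermediate
16 | (1R,2R,4R,5R,6R,8R)-4,8-bis[2,4-bis(benzyloxy)phenyl]-2,6-bis[4-(benzyloxy)phenyl]-3,7-dioxabicyclo[3.3.0]octane (2,6-exo-4,8-endo) | [C@H]2(c3ccc(OCc4ccccc4)cc3OCc3ccccc3)[C@@H]1[C@H]([C@@H](O2)c3ccc(OCc4ccccc4)cc3)[C@H](c3ccc(OCc4ccccc4)cc3OCc3ccccc3)O[C@H]1c1ccc(OCc2ccccc2)cc1 | intermediate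
17 | cyclic hemiketal of 18: 16 with OH in place of H at one endo-aryl carbon (that carbon not assigned) | OC2(c3ccc(OCc4ccccc4)cc3OCc3ccccc3)[C@@H]1[C@H]([C@@H](O2)c3ccc(OCc4ccccc4)cc3)[C@H](c3ccc(OCc4ccccc4)cc3OCc3ccccc3)O[C@H]1c1ccc(OCc2ccccc2)cc1 | intermediate
18 | [2,4-bis(benzyloxy)phenyl][(2R,3R,4R,5R)-5-[2,4-bis(benzyloxy)phenyl]-2-[4-(benzyloxy)phenyl]-4-{(R)-[4-(benzyloxy)phenyl](hydroxy)methyl}oxolan-3-yl]methanone | O=C(c1ccc(OCc2ccccc2)cc1OCc1ccccc1)[C@@H]1[C@H]([C@@H](O)c2ccc(OCc3ccccc3)cc2)[C@H](c2ccc(OCc3ccccc3)cc2OCc2ccccc2)O[C@H]1c1ccc(OCc2ccccc2)cc1 | intermediate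
19 | (2,4-dihydroxyphenyl)[(2R,3R,4R,5R)-5-(2,4-dihydroxyphenyl)-4-[(R)-hydroxy(4-hydroxyphenyl)methyl]-2-(4-hydroxyphenyl)oxolan-3-yl]methanone | O=C(c1ccc(O)cc1O)[C@@H]1[C@H]([C@@H](O)c2ccc(O)cc2)[C@H](c2ccc(O)cc2O)O[C@H]1c1ccc(O)cc1 | target

## Step count and least certain steps

Total: 10 steps. Longest linear sequence: 9 steps (steps 1–6, 8, 9, 10); step 7 is a one-step branch.

**Step 8 (key step).** Most likely failure: deprotonation of the acidic ring-fusion C–H by the strongly basic aryllithium in competition with carbonyl addition, followed by β-elimination of the neighbouring acyloxy group, or a second addition after collapse of a hemiketalate. Both lower the amount of bis-adduct. Fallback, from 11 and back to the route at 15: both lactones of 11 are opened with Me(MeO)NH·HCl/AlMe3 to (2R,3R)-2,3-bis{(R)-[4-(benzyloxy)phenyl](hydroxy)methyl}-N1,N4-dimethoxy-N1,N4-dimethylbutanediamide F1. The hydroxyls are capped with TESOTf/2,6-lutidine to give (2R,3R)-2,3-bis{(R)-[4-(benzyloxy)phenyl][(triethylsilyl)oxy]methyl}-N1,N4-dimethoxy-N1,N4-dimethylbutanediamide F2. Addition of 14 to this amide class stops at the chelated tetrahedral adduct, and its α-hydrogens are far less acidic than those of a lactone; work-up gives (2R,3R)-1,4-bis[2,4-bis(benzyloxy)phenyl]-2,3-bis{(R)-[4-(benzyloxy)phenyl][(triethylsilyl)oxy]methyl}butane-1,4-dione F3. Buffered HF·pyridine removes the silyl groups and gives 15, which is reduced as in step 8.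

**Step 9.** Most likely failure: a second oxidation at the equivalent site before the first is complete, because the two sites are remote and nearly independent, together with slower oxidation of the freed benzylic alcohol; the mono-oxidised product would then be only part of a statistical mixture. Fallback, from 11 and back to the route at 18, with no oxidation: one equivalent of 14 is added to 11 to give the hemiketal lactone 8-[2,4-bis(benzyloxy)phenyl]-2,6-bis[4-(benzyloxy)phenyl]-8-hydroxy-3,7-dioxabicyclo[3.3.0]octan-4-one F4. Reduction with Et3SiH/BF3·OEt2 gives (1S,2R,5R,6R,8R)-8-[2,4-bis(benzyloxy)phenyl]-2,6-bis[4-(benzyloxy)phenyl]-3,7-dioxabicyclo[3.3.0]octan-4-one F5 (8-aryl endo). A second portion of 14 is added to the remaining lactone; the hemiketal 17 so formed opens to 18. Unreacted 11 and bis-adduct 15 from the first addition are separated and re-used.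

**Step 3.** Most likely failure: slow or reversible addition and loss of diastereoselectivity, because the enolate is delocalised into the styrene-type alkene and its partner is an electron-rich aldehyde; reaction through the far end of the extended enolate is a further possibility. Fallback, from 4 and 2 and back to the route at 9, with the two C–C bonds made in the opposite order:
- Lithiated 4 is acylated with methyl 4-chloro-4-oxobutanoate to methyl 4-[(4R)-4-benzyl-2-oxo-1,3-oxazolidin-3-yl]-4-oxobutanoate F6.
- The Evans syn-aldol with 2 and lactonisation, as in step 3, give (4R)-4-benzyl-3-{[(2R,3R)-2-[4-(benzyloxy)phenyl]-5-oxooxolan-3-yl]carbonyl}-1,3-oxazolidin-2-one F7.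
- LiOH/H2O2 gives (2R,3R)-2-[4-(benzyloxy)phenyl]-5-oxooxolane-3-carboxylic acid F8.
- The dianion of F8 (LDA, 2 equiv, THF, −78 °C) adds to 2 to give (2R,3R)-2-[4-(benzyloxy)phenyl]-4-{[4-(benzyloxy)phenyl](hydroxy)methyl}-5-oxooxolane-3-carboxylic acid F9 as a mixture at the two new centres.
- Acetylation and elimination (Ac2O, Et3N, DMAP; then DBU) remove both new centres and give 9.

**Step 5.** Most likely failure: electrophilic bromination of the benzyloxy-substituted rings in competition with attack on the electron-poor alkene. Fallback, from 9 directly to 11 with no new compound: proton-induced hydrolactonisation (TfOH, catalytic, CH2Cl2, low temperature), in which protonation of the unsaturated lactone makes the benzylic carbon electrophilic and the carboxyl group closes the ring with the only possible cis fusion. This skips 10 and step 6, but it passes through a benzylic cation in acid, so the optical purity of 11 would have to be checked.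

**Step 10.** Most likely failure: hydrogenolysis of the oxygen-activated benzylic C–O bonds (the carbinol and the C5–O1 bond) once the phenols are free, or reduction of the ketone. Fallback, from 16 and back to the route at 19, exchanging the protecting groups before the oxidation, where neither carbinol nor ketone is present:
- 16 is hydrogenolysed (H2, 10% Pd/C) to (1R,2R,4R,5R,6R,8R)-4,8-bis(2,4-dihydroxyphenyl)-2,6-bis(4-hydroxyphenyl)-3,7-dioxabicyclo[3.3.0]octane F10.
- TBSCl/imidazole gives the hexakis(tert-butyldimethylsilyl) ether of that hexaphenol F11.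
- DDQ in wet CH2Cl2, as in step 9, gives the hexakis(tert-butyldimethylsilyl) ether of 19 F12.
- TBAF buffered with AcOH at 0 °C releases 19 without touching a C–O bond.

## Further compounds

F1 | step 8 | (2R,3R)-2,3-bis{(R)-[4-(benzyloxy)phenyl](hydroxy)methyl}-N1,N4-dimethoxy-N1,N4-dimethylbutanediamide | CON(C)C(=O)[C@@H]([C@@H](O)c1ccc(OCc2ccccc2)cc1)[C@H]([C@@H](O)c1ccc(OCc2ccccc2)cc1)C(=O)N(C)OC
F2 | step 8 | (2R,3R)-2,3-bis{(R)-[4-(benzyloxy)phenyl][(triethylsilyl)oxy]methyl}-N1,N4-dimethoxy-N1,N4-dimethylbutanediamide | CON(C)C(=O)[C@@H]([C@@H](O[Si](CC)(CC)CC)c1ccc(OCc2ccccc2)cc1)[C@H]([C@@H](O[Si](CC)(CC)CC)c1ccc(OCc2ccccc2)cc1)C(=O)N(C)OC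
F3 | step 8 | (2R,3R)-1,4-bis[2,4-bis(benzyloxy)phenyl]-2,3-bis{(R)-[4-(benzyloxy)phenyl][(triethylsilyl)oxy]methyl}butane-1,4-dione | O=C(c1ccc(OCc2ccccc2)cc1OCc1ccccc1)[C@@H]([C@@H](O[Si](CC)(CC)CC)c1ccc(OCc2ccccc2)cc1)[C@H]([C@@H](O[Si](CC)(CC)CC)c1ccc(OCc2ccccc2)cc1)C(=O)c1ccc(OCc2ccccc2)cc1OCc1ccccc1
F4 | step 9 | 8-[2,4-bis(benzyloxy)phenyl]-2,6-bis[4-(benzyloxy)phenyl]-8-hydroxy-3,7-dioxabicyclo[3.3.0]octan-4-one (C8 not assigned, other centres as in 11) | OC2(c3ccc(OCc4ccccc4)cc3OCc3ccccc3)[C@@H]1[C@H]([C@@H](O2)c3ccc(OCc4ccccc4)cc3)C(=O)O[C@H]1c1ccc(OCc2ccccc2)cc1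
F5 | step 9 | (1S,2R,5R,6R,8R)-8-[2,4-bis(benzyloxy)phenyl]-2,6-bis[4-(benzyloxy)phenyl]-3,7-dioxabicyclo[3.3.0]octan-4-one | [C@H]2(c3ccc(OCc4ccccc4)cc3OCc3ccccc3)[C@@H]1[C@H]([C@@H](O2)c3ccc(OCc4ccccc4)cc3)C(=O)O[C@H]1c1ccc(OCc2ccccc2)cc1
F6 | step 3 | methyl 4-[(4R)-4-benzyl-2-oxo-1,3-oxazolidin-3-yl]-4-oxobutanoate | COC(=O)CCC(=O)N1C(=O)OC[C@H]1Cc1ccccc1
F7 | step 3 | (4R)-4-benzyl-3-{[(2R,3R)-2-[4-(benzyloxy)phenyl]-5-oxooxolan-3-yl]carbonyl}-1,3-oxazolidin-2-one | O=C1O[C@@H](c2ccc(OCc3ccccc3)cc2)[C@H](C(=O)N2C(=O)OC[C@H]2Cc2ccccc2)C1
F8 | step 3 | (2R,3R)-2-[4-(benzyloxy)phenyl]-5-oxooxolane-3-carboxylic acid | O=C1O[C@@H](c2ccc(OCc3ccccc3)cc2)[C@H](C(O)=O)C1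
F9 | step 3 | (2R,3R)-2-[4-(benzyloxy)phenyl]-4-{[4-(benzyloxy)phenyl](hydroxy)methyl}-5-oxooxolane-3-carboxylic acid (C4 and carbinol carbon mixed) | O=C1O[C@@H](c2ccc(OCc3ccccc3)cc2)[C@H](C(O)=O)C1C(O)c1ccc(OCc2ccccc2)cc1
F0 | step 5 | none | none
F10 | step 10 | (1R,2R,4R,5R,6R,8R)-4,8-bis(2,4-dihydroxyphenyl)-2,6-bis(4-hydroxyphenyl)-3,7-dioxabicyclo[3.3.0]octane | [C@H]2(c3ccc(O)cc3O)[C@@H]1[C@H]([C@@H](O2)c3ccc(O)cc3)[C@H](c3ccc(O)cc3O)O[C@H]1c1ccc(O)cc1
F11 | step 10 | hexakis(tert-butyldimethylsilyl) ether of F10 | [C@H]2(c3ccc(O[Si](C)(C)C(C)(C)C)cc3O[Si](C)(C)C(C)(C)C)[C@@H]1[C@H]([C@@H](O2)c3ccc(O[Si](C)(C)C(C)(C)C)cc3)[C@H](c3ccc(O[Si](C)(C)C(C)(C)C)cc3O[Si](C)(C)C(C)(C)C)O[C@H]1c1ccc(O[Si](C)(C)C(C)(C)C)cc1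
F12 | step 10 | hexakis(tert-butyldimethylsilyl) ether of 19 (six phenolic oxygens silylated, carbinol free) | O=C(c1ccc(O[Si](C)(C)C(C)(C)C)cc1O[Si](C)(C)C(C)(C)C)[C@@H]1[C@H]([C@@H](O)c2ccc(O[Si](C)(C)C(C)(C)C)cc2)[C@H](c2ccc(O[Si](C)(C)C(C)(C)C)cc2O[Si](C)(C)C(C)(C)C)O[C@H]1c1ccc(O[Si](C)(C)C(C)(C)C)cc1
A1 | alternative 1 | (1R,2R,5R,6R)-2,6-bis(4-hydroxyphenyl)-3,7-dioxabicyclo[3.3.0]octane-4,8-dione | O=C2[C@@H]1[C@H]([C@@H](O2)c3ccc(O)cc3)C(=O)O[C@H]1c1ccc(O)cc1
A2 | alternative 1 | (2S,3S)-2,3-bis(4-hydroxybenzyl)succinic acid | OC(=O)[C@@H](Cc1ccc(O)cc1)[C@H](Cc1ccc(O)cc1)C(O)=O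
A3 | alternative 2 | (4R,4'R)-3,3'-(butanedioyl)bis(4-benzyl-1,3-oxazolidin-2-one) | O=C(CCC(=O)N1[C@H](Cc2ccccc2)COC1=O)N1[C@H](Cc2ccccc2)COC1=O
A4 | alternative 2 | 4-(methoxymethoxy)benzaldehyde | O=Cc1ccc(OCOC)cc1
A5 | alternative 2 | (4R,4'R)-3,3'-{(2R,3R)-2,3-bis[(R)-hydroxy[4-(methoxymethoxy)phenyl]methyl]butanedioyl}bis(4-benzyl-1,3-oxazolidin-2-one) | O=C(N1[C@H](Cc2ccccc2)COC1=O)[C@@H]([C@@H](O)c1ccc(OCOC)cc1)[C@H]([C@@H](O)c1ccc(OCOC)cc1)C(=O)N1[C@H](Cc2ccccc2)COC1=O
A6 | alternative 2 | (1R,2R,5R,6R)-2,6-bis[4-(methoxymethoxy)phenyl]-3,7-dioxabicyclo[3.3.0]octane-4,8-dione | O=C2[C@@H]1[C@H]([C@@H](O2)c3ccc(OCOC)cc3)C(=O)O[C@H]1c1ccc(OCOC)cc1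
A7 | alternative 3 | dimethyl 2,3-bis[4-(methoxymethoxy)benzoyl]succinate | COC(=O)C(C(=O)c1ccc(OCOC)cc1)C(C(=O)OC)C(=O)c1ccc(OCOC)cc1
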